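The flavone is disconnected at C4a–C4, C4–C3 and O1–C2. Because the C4 carbonyl of the pyranone (ring C) lies between C4a of ring A and the alkene carbon C3, it can be supplied as carbon monoxide between an aryl iodide (future C4a) and the terminal carbon of an arylacetylene that already carries ring B on the future C2. One palladium-catalysed operation joins the three components and lets the adjacent phenol oxygen (O1 on C8a) close ring C. The precursor is a pentasubstituted ortho-iodophenol whose only free hydroxyl sits beside the methoxy group (future C8), with the future 5- and 7-oxygens masked as isopropyl ethers.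

Key step: step 7

Remark: the target has no stereocentre and no stereogenic axis, so it is achiral and no step needs to control configuration. The mapping used throughout is iodine carbon → C4a, phenol carbon → C8a, methoxy carbon → C8.

Step 1
Reactants: 1 2,4,6-trihydroxybenzaldehyde; 2 2-bromopropane
Product: 3 2-hydroxy-4,6-diisopropoxybenzaldehyde
Conditions: i-PrBr (2.2 equiv), K2CO3 (2.2 equiv), DMF, 50 °C
Reagents that add atoms: 2-bromopropane (compound 2, also listed as reactant), CC(C)Br
Why: Williamson etherification should alkylate the para hydroxyl and one ortho hydroxyl, while the last ortho hydroxyl is held back by its hydrogen bond to the formyl oxygen, as is usual for 2,4,6-trihydroxyaryl carbonyl compounds.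

Step 2
Reactants: 3 2-hydroxy-4,6-diisopropoxybenzaldehyde
Product: 4 2,4-diisopropoxy-6-(methoxymethoxy)benzaldehyde
Conditions: NaH (1.2 equiv), MOMCl (1.3 equiv), THF–DMF, 0 °C → rt
Reagents that add atoms: chloromethyl methyl ether, COCCl
Why: O-alkylation of the fully formed sodium phenoxide overcomes the chelation of this hydroxyl, and the resulting MOM acetal later serves both as the temporary mask of the future O1 and as the ortho-directing group.

Step 3
Reactants: 4 2,4-diisopropoxy-6-(methoxymethoxy)benzaldehyde
Product: 6 2,4-diisopropoxy-6-(methoxymethoxy)phenol, via aryl formate 5 (not isolated)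
Conditions: mCPBA (1.2 equiv), CH2Cl2, 0 °C → rt; then K2CO3 (cat.), MeOH, rt, under argon
Reagents that add atoms: meta-chloroperbenzoic acid, OOC(=O)c1cccc(Cl)c1
Why: In this Baeyer–Villiger (Dakin-type) oxidation the electron-rich trialkoxyaryl group migrates in preference to hydride to give the aryl formate, which mild methanolysis should cleave without touching the acetal or the isopropyl ethers.

Step 4
Reactants: 6 2,4-diisopropoxy-6-(methoxymethoxy)phenol
Product: 7 1,5-diisopropoxy-2-methoxy-3-(methoxymethoxy)benzene
Conditions: MeI (1.5 equiv), K2CO3 (1.5 equiv), acetone, 40 °C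
Reagents that add atoms: iodomethane, CI
Why: Williamson methylation of the only free phenol fixes the methoxy group on the carbon that becomes C8.

Step 5
Reactants: 7 1,5-diisopropoxy-2-methoxy-3-(methoxymethoxy)benzene
Product: 9 2-iodo-1,5-diisopropoxy-4-methoxy-3-(methoxymethoxy)benzene, via aryllithium 8 (not isolated)
Conditions: n-BuLi (1.2 equiv), TMEDA, THF, −78 → 0 °C; then I2 (1.3 equiv), THF, −78 °C → rt
Reagents that add atoms: iodine, II
Why: In this directed ortho-metalation and iodinolysis the MOM ether binds butyllithium, and its only free ortho position, also flanked by an isopropoxy group, should be deprotonated in preference to the position between the two bulky, weakly coordinating isopropoxy groups.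

Step 6
Reactants: 9 2-iodo-1,5-diisopropoxy-4-methoxy-3-(methoxymethoxy)benzene
Product: 10 2-iodo-3,5-diisopropoxy-6-methoxyphenol
Conditions: HCl (cat., 2 M in MeOH), MeOH, rt
Reagents that add atoms: none
Why: Acid-catalysed transacetalisation to methanol removes the MOM group, while the isopropyl ethers, the methyl ether and the aryl iodide should be inert to dilute methanolic acid at room temperature.

Step 7
Reactants: 10 2-iodo-3,5-diisopropoxy-6-methoxyphenol; 11 5-ethynyl-1,2,3-trimethoxybenzene; 12 carbon monoxide
Product: 15 5,7-diisopropoxy-8-methoxy-2-(3,4,5-trimethoxyphenyl)chromen-4-one, via hydroxyaryl ynone 13 (not isolated), via diethylamino enone 14 (not isolated)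
Conditions: 11 (1.3 equiv), CO (20 bar), PdCl2(dppf) (5 mol%), Et2NH, 120 °C
Reagents that add atoms: carbon monoxide (compound 12, also listed as reactant), [C-]#[O+]
Why: Pd(0) inserts into the C–I bond of 10, CO insertion gives the aroyl–palladium species, and coupling with the amine-deprotonated alkyne followed by reductive elimination delivers ynone 13, creating C4a–C4 and C4–C3. Diethylamine then adds to the ynone to give the β-amino enone 14, whose β-carbon (future C2) is attacked by the ortho phenol oxygen with loss of the amine, forming O1–C2. The closest known reaction type is the palladium-catalysed carbonylative Sonogashira coupling–cyclisation of 2-iodophenols with terminal alkynes to flavones. The one ring formed, the pyranone, closes in a net 6-endo-dig oxa-Michael mode (addition–elimination on the enaminone), and no stereocentre is created. The step needs 6-endo closure rather than 5-exo closure to an aurone, which the secondary amine secures because 14 is electrophilic only at C2; it also needs the 8-methoxy ring fusion, which the substrate secures because the only free hydroxyl next to iodine is the one beside the methoxy group, the other flanking oxygen being an isopropyl ether. The methyl and isopropyl ethers are spectators under these basic, non-acidic conditions.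

Step 8
Reactants: 15 5,7-diisopropoxy-8-methoxy-2-(3,4,5-trimethoxyphenyl)chromen-4-one
Product: 17 5,7-dihydroxy-8-methoxy-2-(3,4,5-trimethoxyphenyl)chromen-4-one (3',4',5'-trimethoxywogonin), via bis(dichloroboryl) ether 16 (not isolated)
Conditions: BCl3 (1 M in CH2Cl2, 5 equiv), CH2Cl2, −78 → 0 °C; then H2O
Reagents that add atoms: none
Why: In this Lewis-acid dealkylation BCl3 cleaves secondary alkyl aryl ethers by ionisation to the isopropyl cation (the peri 5-ether further helped by chelation to the C4 carbonyl) much faster than it attacks non-chelated methyl ethers at or below 0 °C, so the four methoxy groups should remain.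

Compound list
1 | 2,4,6-trihydroxybenzaldehyde | O=Cc1c(O)cc(O)cc1O | starting material
2 | 2-bromopropane | CC(C)Br | starting material
3 | 2-hydroxy-4,6-diisopropoxybenzaldehyde | O=Cc1c(O)cc(OC(C)C)cc1OC(C)C | intermediate
4 | 2,4-diisopropoxy-6-(methoxymethoxy)benzaldehyde | O=Cc1c(OCOC)cc(OC(C)C)cc1OC(C)C | intermediate
5 | 2,4-diisopropoxy-6-(methoxymethoxy)phenyl formate (in situ, step 3) | O=COc1c(OCOC)cc(OC(C)C)cc1OC(C)C | intermediate
6 | 2,4-diisopropoxy-6-(methoxymethoxy)phenol | Oc1c(OCOC)cc(OC(C)C)cc1OC(C)C | intermediate
7 | 1,5-diisopropoxy-2-methoxy-3-(methoxymethoxy)benzene | COc1c(OCOC)cc(OC(C)C)cc1OC(C)C | intermediate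
8 | [4,6-diisopropoxy-3-methoxy-2-(methoxymethoxy)phenyl]lithium (in situ, step 5) | [Li]c1c(OCOC)c(OC)c(OC(C)C)cc1OC(C)C | intermediate
9 | 2-iodo-1,5-diisopropoxy-4-methoxy-3-(methoxymethoxy)benzene | COc1c(OCOC)c(I)c(OC(C)C)cc1OC(C)C | intermediate
10 | 2-iodo-3,5-diisopropoxy-6-methoxyphenol | COc1c(O)c(I)c(OC(C)C)cc1OC(C)C | intermediate
11 | 5-ethynyl-1,2,3-trimethoxybenzene | C#Cc1cc(OC)c(OC)c(OC)c1 | starting material
12 | carbon monoxide | [C-]#[O+] | starting material
13 | 1-(2-hydroxy-4,6-diisopropoxy-3-methoxyphenyl)-3-(3,4,5-trimethoxyphenyl)prop-2-yn-1-one (in situ, step 7) | COc1cc(C#CC(=O)c2c(O)c(OC)c(OC(C)C)cc2OC(C)C)cc(OC)c1OC | intermediate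
14 | 3-(diethylamino)-1-(2-hydroxy-4,6-diisopropoxy-3-methoxyphenyl)-3-(3,4,5-trimethoxyphenyl)prop-2-en-1-one (in situ, step 7; alkene geometry not fixed, both isomers cyclise) | CCN(CC)C(=CC(=O)c1c(O)c(OC)c(OC(C)C)cc1OC(C)C)c1cc(OC)c(OC)c(OC)c1 | intermediate
15 | 5,7-diisopropoxy-8-methoxy-2-(3,4,5-trimethoxyphenyl)chromen-4-one | COc1cc(-c2cc(=O)c3c(OC(C)C)cc(OC(C)C)c(OC)c3o2)cc(OC)c1OC | intermediate
16 | 5,7-bis(dichloroboryloxy)-8-methoxy-2-(3,4,5-trimethoxyphenyl)chromen-4-one (in situ, step 8) | COc1cc(-c2cc(=O)c3c(OB(Cl)Cl)cc(OB(Cl)Cl)c(OC)c3o2)cc(OC)c1OC | intermediate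
17 | 5,7-dihydroxy-8-methoxy-2-(3,4,5-trimethoxyphenyl)chromen-4-one (3',4',5'-trimethoxywogonin) | COc1cc(-c2cc(=O)c3c(O)cc(O)c(OC)c3o2)cc(OC)c1OC | target

Total step count: 8. Longest linear sequence: 8 steps (1 → 17); alkyne 11 and carbon monoxide 12 are used as purchased.

Steps most likely to fail

Step 7. Oxidative addition into the electron-rich C–I bond flanked on both sides may be slow, so that aminocarbonylation by diethylamine, hydrodeiodination or alkyne oligomerisation could overtake ynone formation. The fallback builds the ynone without palladium or carbon monoxide, setting out from 7 and 11 and returning at 13 and then 15. Alkyne 11 is lithiated (n-BuLi, THF, −78 °C) and formylated with DMF to 3-(3,4,5-trimethoxyphenyl)prop-2-ynal F1. Compound 7 is metalated as in step 5 to aryllithium 8, which adds 1,2 to F1 and, after aqueous NH4Cl quench, should give the racemic propargylic alcohol 1-[4,6-diisopropoxy-3-methoxy-2-(methoxymethoxy)phenyl]-3-(3,4,5-trimethoxyphenyl)prop-2-yn-1-ol F2, whose carbinol centre is removed in the next operation. MnO2 in CH2Cl2 should oxidise it to 1-[4,6-diisopropoxy-3-methoxy-2-(methoxymethoxy)phenyl]-3-(3,4,5-trimethoxyphenyl)prop-2-yn-1-one F3. Methanolic HCl then removes the acetal to give ynone 13, and diethylamine in ethanol at 60 °C closes it through enaminone 14 to flavone 15.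

Step 5. Metalation could occur in part between the two isopropoxy groups, or lithium–iodine exchange between product and unreacted aryllithium could scramble the iodide during the quench. The fallback replaces the acetal by the strongest oxygen-based directing group and a base-labile unmasking; it sets out from 7 and returns at 10. Methanolic HCl converts 7 into 3,5-diisopropoxy-2-methoxyphenol F4. NaH and diethylcarbamoyl chloride in THF give 3,5-diisopropoxy-2-methoxyphenyl N,N-diethylcarbamate F5. s-BuLi/TMEDA in THF at −78 °C, followed by iodine at the same temperature (kept cold to avoid the anionic ortho-Fries shift), should give 2-iodo-3,5-diisopropoxy-6-methoxyphenyl N,N-diethylcarbamate F6. NaOH in refluxing ethanol and acidic work-up then release iodophenol 10.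

Step 1. Partial alkylation with a secondary bromide may stop unevenly or run on to the triether, giving a mixture that is tedious to separate. The fallback alkylates exhaustively and then removes one group under chelation control; it sets out from 1 and returns at 3. Excess 2-bromopropane and K2CO3 in DMF at 80 °C give 2,4,6-triisopropoxybenzaldehyde F7. BCl3 (1.05 equiv) in CH2Cl2 at −78 °C should then cleave only one ether ortho to the formyl group, because the boron chelate formed after the first cleavage deactivates the carbonyl towards a second one, giving 3 after aqueous work-up.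

Further compounds
F1 | step 7 | 3-(3,4,5-trimethoxyphenyl)prop-2-ynal | O=CC#Cc1cc(OC)c(OC)c(OC)c1
F2 | step 7 | 1-[4,6-diisopropoxy-3-methoxy-2-(methoxymethoxy)phenyl]-3-(3,4,5-trimethoxyphenyl)prop-2-yn-1-ol (racemic) | COCOc1c(OC)c(OC(C)C)cc(OC(C)C)c1C(O)C#Cc1cc(OC)c(OC)c(OC)c1
F3 | step 7 | 1-[4,6-diisopropoxy-3-methoxy-2-(methoxymethoxy)phenyl]-3-(3,4,5-trimethoxyphenyl)prop-2-yn-1-one | COCOc1c(OC)c(OC(C)C)cc(OC(C)C)c1C(=O)C#Cc1cc(OC)c(OC)c(OC)c1
F4 | step 5 | 3,5-diisopropoxy-2-methoxyphenol | COc1c(O)cc(OC(C)C)cc1OC(C)C
F5 | step 5 | 3,5-diisopropoxy-2-methoxyphenyl N,N-diethylcarbamate | CCN(CC)C(=O)Oc1cc(OC(C)C)cc(OC(C)C)c1OC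
F6 | step 5 | 2-iodo-3,5-diisopropoxy-6-methoxyphenyl N,N-diethylcarbamate | CCN(CC)C(=O)Oc1c(I)c(OC(C)C)cc(OC(C)C)c1OC
F7 | step 1 | 2,4,6-triisopropoxybenzaldehyde | O=Cc1c(OC(C)C)cc(OC(C)C)cc1OC(C)C
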